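**Plan**

1. Numbering: ring A (cyclopentane) is C1 (quaternary, CH3 and ring B), C2 (CMe2), C3 (CHBr), C4 (CH2), C5 (CHOH); ring B (cyclohexane) is C1' (carbinol), C2', C3', C4' (CMeCl), C5' (CHBr), C6'.
2. Enabling feature: the ring B halogens sit on the adjacent carbons C4' and C5', Cl cis and Br trans to the C1' hydroxyl. An all-cis 1',4',5'-triol maps onto this by retention at C4' and inversion at C5', and its C4'–C5' bond joins two carbonyl carbons of a 1,6-keto aldehyde hung on C1'.
3. Cuts: C3–Br, C5'–Br and C4'–Cl back to C–O; C4'–C5' (SmI2 pinacol, ring B); C1'–C6' and C1'–C2' (allyl and 3-methylbut-3-enyl nucleophiles on the ring A carboxyl carbon); C1–CH3 (enolate methylation); C1–C2 (rhodium carbenoid C–H insertion, ring A); one Claisen C–C bond.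
4. Forward order: acyclic diazo keto ester, ring A (step 5), C1 quaternary centre, two arms on C1', ring B (step 13), then the three halogens.
5. Stereochemistry: C3 and C5 come from two Ru–BINAP hydrogenations, C1 from Fráter–Seebach methylation anti to the C5 alkoxide, C1' from the order of arm addition (allyl last, anti to C2), and C4'/C5' from samarium chelation to the C1' hydroxyl. The end game is inversion at C5' (cyclic sulfate, LiBr), retention at C4' (bromonium ion) and inversion at C3 (Appel).

Key step: step 13

Remark on the chemistry: 8 is written without a descriptor at C1 because its C1 epimers should equilibrate through the enol (C1 is flattened again in step 7); allylmagnesium bromide 16 is taken as the commercial ether solution.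

**Route**

Step 1
Reactants: 1 methyl 4-methyl-3-oxopentanoate
Product: 2 methyl (3R)-3-hydroxy-4-methylpentanoate
Conditions: H2 (50 atm), RuCl2[(S)-BINAP] (0.1 mol %), MeOH, 50 °C
Reagents that add atoms: none
Why: Noyori asymmetric hydrogenation of a β-keto ester, in which the chelated Ru–(S)-BINAP hydride reduces one ketone face and should set the future C3 carbinol as R (isopropyl outranks CH2CO2Me, hence R from the S ligand).

Step 2
Reactants: 2 methyl (3R)-3-hydroxy-4-methylpentanoate
Product: 3 methyl (3R)-3-[(tert-butyldimethylsilyl)oxy]-4-methylpentanoate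
Conditions: TBSCl, imidazole, DMF, rt
Reagents that add atoms: tert-butyldimethylsilyl chloride, CC(C)(C)[Si](C)(C)Cl
Why: standard imidazole-mediated silylation of a secondary alcohol; the bulky, weakly basic silyl ether should stay out of the later carbenoid step and lasts until step 18.

Step 3
Reactants: 3 methyl (3R)-3-[(tert-butyldimethylsilyl)oxy]-4-methylpentanoate; 4 tert-butyl acetate
Product: 6 tert-butyl (5R)-5-[(tert-butyldimethylsilyl)oxy]-6-methyl-3-oxoheptanoate, via lithium enolate of tert-butyl acetate 5 (not isolated)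
Conditions: 4 (3.5 equiv), LiN(iPr)2, THF, −78 °C; then 3, −78 → −20 °C
Reagents that add atoms: none
Why: crossed Claisen condensation of a methyl ester and excess lithium tert-butyl acetate enolate, in which the product rests as its enolate so that no second addition occurs and the silyloxy stereocentre is not touched.

Step 4
Reactants: 6 tert-butyl (5R)-5-[(tert-butyldimethylsilyl)oxy]-6-methyl-3-oxoheptanoate
Product: 7 tert-butyl (5R)-5-[(tert-butyldimethylsilyl)oxy]-2-diazo-6-methyl-3-oxoheptanoate
Conditions: 4-acetamidobenzenesulfonyl azide, Et3N, MeCN, 0 °C → rt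
Reagents that add atoms: 4-acetamidobenzenesulfonyl azide, CC(=O)Nc1ccc(cc1)S(=O)(=O)N=[N+]=[N-]
Why: Regitz diazo transfer to the active methylene group of a β-keto ester.

Step 5
Reactants: 7 tert-butyl (5R)-5-[(tert-butyldimethylsilyl)oxy]-2-diazo-6-methyl-3-oxoheptanoate
Product: 8 tert-butyl (3R)-3-[(tert-butyldimethylsilyl)oxy]-2,2-dimethyl-5-oxocyclopentane-1-carboxylate
Conditions: Rh2(OAc)4 (1 mol %), CH2Cl2, 40 °C, slow addition
Reagents that add atoms: none
Why: intramolecular 1,5 C–H insertion of the rhodium carbenoid of an α-diazo-β-keto ester into the isopropyl methine, the only C–H that leads to a five-membered ring, should close ring A through the C1–C2 bond and create the gem-dimethyl carbon C2; no lasting stereocentre is formed.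

Step 6
Reactants: 8 tert-butyl (3R)-3-[(tert-butyldimethylsilyl)oxy]-2,2-dimethyl-5-oxocyclopentane-1-carboxylate
Product: 9 tert-butyl (1R,3R,5R)-3-[(tert-butyldimethylsilyl)oxy]-5-hydroxy-2,2-dimethylcyclopentane-1-carboxylate
Conditions: H2 (80 atm), RuCl2[(R)-BINAP] (1 mol %), CH2Cl2, 50 °C
Reagents that add atoms: none
Why: Noyori hydrogenation under dynamic kinetic resolution of a cyclic β-keto ester, in which C1 epimerises through the enol while the (R)-BINAP catalyst is expected to fix the C5 carbinol as R (trans to the C3 silyloxy group) and give the trans hydroxy ester usual in CH2Cl2.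

Step 7
Reactants: 9 tert-butyl (1R,3R,5R)-3-[(tert-butyldimethylsilyl)oxy]-5-hydroxy-2,2-dimethylcyclopentane-1-carboxylate
Product: 11 tert-butyl (1S,3R,5R)-3-[(tert-butyldimethylsilyl)oxy]-5-hydroxy-1,2,2-trimethylcyclopentane-1-carboxylate, via dilithium alkoxide enolate 10 (not isolated)
Conditions: LiN(iPr)2 (2.3 equiv), THF, −78 → −20 °C; then MeI, DMPU, −78 → 0 °C
Reagents that add atoms: iodomethane, CI
Why: Fráter–Seebach alkylation, in which the chelated alkoxide enolate is methylated on the face opposite the C5 alkoxide, so the new C1 methyl should be trans and the ester cis to the C5 hydroxyl (C1 becomes S).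

Step 8
Reactants: 11 tert-butyl (1S,3R,5R)-3-[(tert-butyldimethylsilyl)oxy]-5-hydroxy-1,2,2-trimethylcyclopentane-1-carboxylate
Product: 12 (1S,3R,5R)-3-[(tert-butyldimethylsilyl)oxy]-5-hydroxy-1,2,2-trimethylcyclopentane-1-carboxylic acid
Conditions: 85 % aq. H3PO4, toluene, rt
Reagents that add atoms: none
Why: acid-mediated tert-butyl ester cleavage by alkyl–oxygen fission (AAL1), which needs no attack at the very hindered carbonyl carbon and under aqueous phosphoric acid is known to spare TBS ethers.

Step 9
Reactants: 12 (1S,3R,5R)-3-[(tert-butyldimethylsilyl)oxy]-5-hydroxy-1,2,2-trimethylcyclopentane-1-carboxylic acid; 13 4-bromo-2-methylbut-1-ene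
Product: 15 1-[(1S,3R,5R)-3-[(tert-butyldimethylsilyl)oxy]-5-hydroxy-1,2,2-trimethylcyclopentyl]-4-methylpent-4-en-1-one, via (3-methylbut-3-en-1-yl)lithium 14 (not isolated)
Conditions: 13, Li, Et2O, −10 °C; then 12 (0.28 equiv), THF, −78 °C → rt; inverse quench into cold aq. NH4Cl
Reagents that add atoms: none
Why: ketone synthesis by addition of an organolithium to a lithium carboxylate, whose gem-diolate adduct holds until work-up, so exactly one 3-methylbut-3-enyl arm is placed on the future C1' carbon with no stereocentre affected.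

Step 10
Reactants: 15 1-[(1S,3R,5R)-3-[(tert-butyldimethylsilyl)oxy]-5-hydroxy-1,2,2-trimethylcyclopentyl]-4-methylpent-4-en-1-one; 16 allylmagnesium bromide
Product: 17 (1R,2S,4R)-4-[(tert-butyldimethylsilyl)oxy]-2-[(4R)-4-hydroxy-7-methylocta-1,7-dien-4-yl]-2,3,3-trimethylcyclopentan-1-ol
Conditions: 16 (3 equiv), THF, −78 °C
Reagents that add atoms: none
Why: Grignard addition to a β-hydroxy ketone, in which the magnesium chelate between the C5 alkoxide and the carbonyl (and equally the Felkin–Anh model with C2 as the large group) exposes the face on the side of the C1 methyl, so allyl should enter anti to the gem-dimethyl carbon C2 and set C1' as R.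

Step 11
Reactants: 17 (1R,2S,4R)-4-[(tert-butyldimethylsilyl)oxy]-2-[(4R)-4-hydroxy-7-methylocta-1,7-dien-4-yl]-2,3,3-trimethylcyclopentan-1-ol
Product: 18 C5 tert-butyl carbonate of 17 (C1' hydroxyl free; C3 OTBS)
Conditions: Boc2O, DMAP (20 mol %), MeCN, rt
Reagents that add atoms: di-tert-butyl dicarbonate, CC(C)(C)OC(=O)OC(=O)OC(C)(C)C
Why: DMAP-catalysed carbonate formation, which should touch only the secondary C5 hydroxyl because the tertiary C1' hydroxyl is flanked by the quaternary C1; O5 is thereby kept from closing a six-membered lactol on the coming aldehyde.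

Step 12
Reactants: 18 C5 tert-butyl carbonate of 17 (C1' hydroxyl free; C3 OTBS)
Product: 20 keto aldehyde: (1'R)-carbinol C1' on ring A bearing a 2-oxoethyl arm (C6'–C5') and a 3-oxobutyl arm (C2'–C4'); C5 OBoc; C3 OTBS, via bis-ozonide 19 (not isolated)
Conditions: O3, CH2Cl2, −78 °C; then PPh3, −78 °C → rt
Reagents that add atoms: ozone, [O-][O+]=O
Why: ozonolysis and reductive work-up, which should cleave both terminal alkenes at once, the allyl arm to the C5' aldehyde and the isopropenyl arm to the C4' methyl ketone.

Step 13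
Reactants: 20 keto aldehyde: (1'R)-carbinol C1' on ring A bearing a 2-oxoethyl arm (C6'–C5') and a 3-oxobutyl arm (C2'–C4'); C5 OBoc; C3 OTBS
Product: 21 ring B all-cis 1',4',5'-triol (1'R,4'S,5'R); C5 OBoc; C3 OTBS
Conditions: SmI2 (2.5 equiv, 0.1 M in THF), THF, −78 °C; aq. NaHCO3
Reagents that add atoms: none
Why: SmI2 passes one electron to the aldehyde carbonyl, the more easily reduced of the two, and the ketyl, now on trivalent samarium, also binds the free C1' hydroxyl (six-membered chelate over C5'–C6'–C1') and the ketone oxygen. The ketyl carbon C5' then adds to the ketone carbon C4' in a 6-exo-trig closure of ring B and a second SmI2 reduces the oxygen radical, which is the known SmI2 intramolecular pinacol coupling of 1,6-keto aldehydes to cis-cyclohexane-1,2-diols. The ring should close through a chair that keeps the bulky ring A substituent of C1' equatorial and the C1' hydroxyl axial. C5' is controlled by the chelate, since its oxygen has to sit axial and syn to the C1' hydroxyl to share the metal. C4' is controlled by the same samarium bridging both new oxygens, which places the C4' oxygen cis to that of C5' and the methyl group on the other face. The step needs reduction of the aldehyde ahead of the ketone and the carbonate (no HMPA, −78 °C) and delivery on the hydroxyl face; the free C1' hydroxyl, with O5 capped as the carbonate, is what should secure the latter.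

Step 14
Reactants: 21 ring B all-cis 1',4',5'-triol (1'R,4'S,5'R); C5 OBoc; C3 OTBS
Product: 22 cyclic carbonate bridging O5 and O1' (six-membered); ring B cis-4',5'-diol; C3 OTBS
Conditions: KOtBu (10 mol %), THF, −20 °C; AcOH quench
Reagents that add atoms: none
Why: base-catalysed intramolecular transcarbonation, in which the C1' alkoxide, the only one that can reach the Boc carbonyl through a six-membered transition state, expels tert-butoxide; the cyclic carbonate masks O5 for step 19 and makes O1' non-nucleophilic, since a free C1' hydroxyl would capture the later bromonium ion as a bridged ether.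

Step 15
Reactants: 22 cyclic carbonate bridging O5 and O1' (six-membered); ring B cis-4',5'-diol; C3 OTBS
Product: 24 4',5'-cyclic sulfate of 22, via cyclic sulfite 23 (not isolated)
Conditions: SOCl2, Et3N, CH2Cl2, 0 °C; then RuCl3·3H2O (1 mol %), NaIO4, MeCN/CCl4/H2O, 0 °C
Reagents that add atoms: thionyl chloride, O=S(Cl)Cl; sodium periodate, [Na+].[O-]I(=O)(=O)=O
Why: cyclic sulfate formation from a cis-1,2-diol through the cyclic sulfite and RuO4-catalysed oxidation, which activates both C–O bonds without touching a stereocentre.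

Step 16
Reactants: 24 4',5'-cyclic sulfate of 22
Product: 26 trans bromohydrin (4'S,5'S): C5' Br on the face opposite the C1' and C4' oxygens; C4' tertiary alcohol; carbonate and C3 OTBS kept, via lithium sulfate half-ester 25 (not isolated)
Conditions: LiBr (1.1 equiv), THF, rt; then H2SO4 (cat.), H2O (2 equiv), THF, rt
Reagents that add atoms: lithium bromide, [Li+].[Br-]
Why: SN2 opening of a cyclic sulfate by bromide at the secondary carbon C5' should invert that centre, and acid-catalysed hydrolysis of the tertiary sulfate half-ester then frees the C4' alcohol with its configuration unchanged.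

Step 17
Reactants: 26 trans bromohydrin (4'S,5'S): C5' Br on the face opposite the C1' and C4' oxygens; C4' tertiary alcohol; carbonate and C3 OTBS kept
Product: 27 4'-chloro-5'-bromo compound (4'S,5'S); carbonate and C3 OTBS kept
Conditions: SOCl2 (1.3 equiv), 2,6-di-tert-butyl-4-methylpyridine, CH2Cl2, −78 → −20 °C
Reagents that add atoms: thionyl chloride, O=S(Cl)Cl
Why: deoxychlorination of a tertiary alcohol through its chlorosulfite with anchimeric assistance, in which the trans C5' bromine expels the leaving group to a bromonium ion on the upper face and chloride returns to the tertiary C4' carbon from the face the oxygen left (internal return), so C4' should keep its configuration.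

Step 18
Reactants: 27 4'-chloro-5'-bromo compound (4'S,5'S); carbonate and C3 OTBS kept
Product: 28 C3 alcohol (3R) of 27
Conditions: HF·pyridine, THF, 0 °C → rt
Reagents that add atoms: none
Why: fluoride-mediated desilylation under weakly acidic, non-basic conditions that should leave the tertiary chloride, the secondary bromide and the carbonate alone.

Step 19
Reactants: 28 C3 alcohol (3R) of 27
Product: 29 C3 bromide (3S): 3,5'-dibromo-4'-chloro cyclic carbonate
Conditions: CBr4, P(n-C8H17)3, toluene, 70 °C
Reagents that add atoms: carbon tetrabromide, BrC(Br)(Br)Br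
Why: Appel bromination through the alkoxyphosphonium salt with SN2 inversion at C3, the trialkylphosphine at 70 °C being the known way to brominate a secondary alcohol next to a gem-dimethyl carbon; bromine should end cis to the C5 oxygen.

Step 20
Reactants: 29 C3 bromide (3S): 3,5'-dibromo-4'-chloro cyclic carbonate
Product: 30 target CNP0158757.1 (1S,3S,5R,1'R,4'S,5'S)
Conditions: K2CO3, MeOH, 0 °C
Reagents that add atoms: none
Why: base-catalysed methanolysis of the cyclic carbonate frees the C5 and C1' hydroxyls; neither alkoxide can reach a C–halogen bond from the rear (O5 is cis to the C3 bromine, O1' cis to the C4' chlorine) and the equatorial ring B halogens lack an antiperiplanar ring hydrogen.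

**Compound list**

1 | methyl 4-methyl-3-oxopentanoate | CC(C)C(=O)CC(=O)OC | starting material
2 | methyl (3R)-3-hydroxy-4-methylpentanoate | CC(C)[C@H](O)CC(=O)OC | intermediate
3 | methyl (3R)-3-[(tert-butyldimethylsilyl)oxy]-4-methylpentanoate | CC(C)[C@H](O[Si](C)(C)C(C)(C)C)CC(=O)OC | intermediate
4 | tert-butyl acetate | CC(=O)OC(C)(C)C | starting material
5 | lithium enolate of tert-butyl acetate | C=C(O[Li])OC(C)(C)C | intermediate
6 | tert-butyl (5R)-5-[(tert-butyldimethylsilyl)oxy]-6-methyl-3-oxoheptanoate | CC(C)[C@H](O[Si](C)(C)C(C)(C)C)CC(=O)CC(=O)OC(C)(C)C | intermediate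
7 | tert-butyl (5R)-5-[(tert-butyldimethylsilyl)oxy]-2-diazo-6-methyl-3-oxoheptanoate | CC(C)[C@H](O[Si](C)(C)C(C)(C)C)CC(=O)C(=[N+]=[N-])C(=O)OC(C)(C)C | intermediate
8 | tert-butyl (3R)-3-[(tert-butyldimethylsilyl)oxy]-2,2-dimethyl-5-oxocyclopentane-1-carboxylate | CC1(C)[C@H](O[Si](C)(C)C(C)(C)C)CC(=O)C1C(=O)OC(C)(C)C | intermediate
9 | tert-butyl (1R,3R,5R)-3-[(tert-butyldimethylsilyl)oxy]-5-hydroxy-2,2-dimethylcyclopentane-1-carboxylate | CC1(C)[C@H](O[Si](C)(C)C(C)(C)C)C[C@@H](O)[C@@H]1C(=O)OC(C)(C)C | intermediate
10 | dilithium alkoxide enolate of 9 | CC1(C)[C@H](O[Si](C)(C)C(C)(C)C)C[C@@H](O[Li])C1=C(O[Li])OC(C)(C)C | intermediate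
11 | tert-butyl (1S,3R,5R)-3-[(tert-butyldimethylsilyl)oxy]-5-hydroxy-1,2,2-trimethylcyclopentane-1-carboxylate | CC1(C)[C@H](O[Si](C)(C)C(C)(C)C)C[C@@H](O)[C@@]1(C)C(=O)OC(C)(C)C | intermediate
12 | (1S,3R,5R)-3-[(tert-butyldimethylsilyl)oxy]-5-hydroxy-1,2,2-trimethylcyclopentane-1-carboxylic acid | CC1(C)[C@H](O[Si](C)(C)C(C)(C)C)C[C@@H](O)[C@@]1(C)C(=O)O | intermediate
13 | 4-bromo-2-methylbut-1-ene | C=C(C)CCBr | starting material
14 | (3-methylbut-3-en-1-yl)lithium | [Li]CCC(C)=C | intermediate
15 | 1-[(1S,3R,5R)-3-[(tert-butyldimethylsilyl)oxy]-5-hydroxy-1,2,2-trimethylcyclopentyl]-4-methylpent-4-en-1-one | CC1(C)[C@H](O[Si](C)(C)C(C)(C)C)C[C@@H](O)[C@@]1(C)C(=O)CCC(C)=C | intermediate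
16 | allylmagnesium bromide | C=CC[Mg]Br | starting material
17 | (1R,2S,4R)-4-[(tert-butyldimethylsilyl)oxy]-2-[(4R)-4-hydroxy-7-methylocta-1,7-dien-4-yl]-2,3,3-trimethylcyclopentan-1-ol | CC1(C)[C@H](O[Si](C)(C)C(C)(C)C)C[C@@H](O)[C@@]1(C)[C@](O)(CC=C)CCC(C)=C | intermediate
18 | C5 tert-butyl carbonate of 17 (C1' hydroxyl free; C3 OTBS) | CC1(C)[C@H](O[Si](C)(C)C(C)(C)C)C[C@@H](OC(=O)OC(C)(C)C)[C@@]1(C)[C@](O)(CC=C)CCC(C)=C | intermediate
19 | bis-ozonide of 18 (two 1,2,4-trioxolanes; ring epimers) | CC1(C)[C@H](O[Si](C)(C)C(C)(C)C)C[C@@H](OC(=O)OC(C)(C)C)[C@@]1(C)[C@](O)(CC2OCOO2)CCC3(C)OCOO3 | intermediate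
20 | keto aldehyde: tert-butyl (1R,2S,4R)-4-[(tert-butyldimethylsilyl)oxy]-2-[(3R)-3-hydroxy-1,6-dioxoheptan-3-yl]-2,3,3-trimethylcyclopentyl carbonate | CC1(C)[C@H](O[Si](C)(C)C(C)(C)C)C[C@@H](OC(=O)OC(C)(C)C)[C@@]1(C)[C@](O)(CC=O)CCC(C)=O | intermediate
21 | ring B all-cis 1',4',5'-triol (1'R,4'S,5'R); C5 OBoc; C3 OTBS | CC1(C)[C@H](O[Si](C)(C)C(C)(C)C)C[C@@H](OC(=O)OC(C)(C)C)[C@@]1(C)[C@@]1(O)CC[C@](C)(O)[C@H](O)C1 | intermediate
22 | cyclic carbonate bridging O5 and O1'; ring B cis-4',5'-diol; C3 OTBS | CC1(C)[C@H](O[Si](C)(C)C(C)(C)C)C[C@@H](OC(=O)O2)[C@@]1(C)[C@]21CC[C@](C)(O)[C@H](O)C1 | intermediate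
23 | 4',5'-cyclic sulfite of 22 (epimers at sulfur) | CC1(C)[C@H](O[Si](C)(C)C(C)(C)C)C[C@@H](OC(=O)O2)[C@@]1(C)[C@]21CC[C@]3(C)OS(=O)O[C@@H]3C1 | intermediate
24 | 4',5'-cyclic sulfate of 22 | CC1(C)[C@H](O[Si](C)(C)C(C)(C)C)C[C@@H](OC(=O)O2)[C@@]1(C)[C@]21CC[C@]3(C)OS(=O)(=O)O[C@@H]3C1 | intermediate
25 | lithium sulfate half-ester: C4' OSO3Li; C5' Br (inverted) | CC1(C)[C@H](O[Si](C)(C)C(C)(C)C)C[C@@H](OC(=O)O2)[C@@]1(C)[C@]21CC[C@](C)(OS(=O)(=O)[O-])[C@@H](Br)C1.[Li+] | intermediate
26 | trans bromohydrin (4'S,5'S); carbonate; C3 OTBS | CC1(C)[C@H](O[Si](C)(C)C(C)(C)C)C[C@@H](OC(=O)O2)[C@@]1(C)[C@]21CC[C@](C)(O)[C@@H](Br)C1 | intermediate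
27 | 4'-chloro-5'-bromo compound (4'S,5'S); carbonate; C3 OTBS | CC1(C)[C@H](O[Si](C)(C)C(C)(C)C)C[C@@H](OC(=O)O2)[C@@]1(C)[C@]21CC[C@](C)(Cl)[C@@H](Br)C1 | intermediate
28 | C3 alcohol (3R) of 27 | CC1(C)[C@H](O)C[C@@H](OC(=O)O2)[C@@]1(C)[C@]21CC[C@](C)(Cl)[C@@H](Br)C1 | intermediate
29 | C3 bromide (3S): 3,5'-dibromo-4'-chloro cyclic carbonate | CC1(C)[C@@H](Br)C[C@@H](OC(=O)O2)[C@@]1(C)[C@]21CC[C@](C)(Cl)[C@@H](Br)C1 | intermediate
30 | CNP0158757.1 (1S,3S,5R,1'R,4'S,5'S) | CC1(C)[C@@H](Br)C[C@@H](O)[C@@]1(C)[C@@]1(O)CC[C@](C)(Cl)[C@@H](Br)C1 | target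

**Step count and risks**

Total: 20 steps. Longest linear sequence: 20 steps (1 to 30).

Step 17 is the most likely to fail. Chloride may enter the bromonium ion at the secondary carbon C5' in the trans-diaxial sense favoured by the chair that keeps ring A equatorial, instead of returning to the tertiary carbon C4'. The fallback sets out from 26 and comes back at 27. The same chlorosulfite activation, or dry HCl in CH2Cl2, is run on purpose to the diaxial product, the 4'-bromo-5'-chloro isomer F1 (Br on C4' on the upper face, Cl on C5' on the lower face). F1 is then heated in chlorobenzene at about 100 °C. The known diaxial-to-diequatorial 1,2-interchange of vicinal dihalides (a dyotropic shift in which each halogen moves to the neighbouring carbon on its own face) should carry it to 27, where both halogens are equatorial and the 1,3-diaxial contact of the C5' chlorine and the C1' oxygen is gone.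

Step 19 comes next. Displacement at C3 is slowed by the neighbouring quaternary C2, so ionisation of the alkoxyphosphonium salt with shift of a C2 methyl group, or elimination toward C4, may outrun it. The fallback sets out from 28 and comes back at 29. The alcohol is converted at −30 °C (Tf2O, pyridine, CH2Cl2) into the C3 trifluoromethanesulfonate F2, and F2 is displaced by Bu4NBr in toluene at 0 °C. The better leaving group and non-ionising solvent should allow inversion well below the temperature at which the skeleton rearranges.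

Step 13 is the third. The samarium chelate to the C1' hydroxyl may not hold, so that ring B closes on the face away from that hydroxyl or the aldehyde is simply reduced. The fallback sets out from 18 and comes back at 21. Ring-closing metathesis (second-generation Grubbs catalyst, CH2Cl2, 40 °C) joins the two arms to the cyclohexenol F3 (C4'=C5' double bond). Hydrogen-bond-directed syn dihydroxylation (OsO4, TMEDA, CH2Cl2, −78 °C, then aq. NaHSO3) should then add both oxygens on the face of the homoallylic C1' hydroxyl and give the all-cis triol 21.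

Further compounds
F1 | step 17 | 4'-bromo-5'-chloro isomer of 27 (trans-diaxial; Br on C4' upper face; Cl on C5' lower face) | CC1(C)[C@H](O[Si](C)(C)C(C)(C)C)C[C@@H](OC(=O)O2)[C@@]1(C)[C@]21CC[C@@](C)(Br)[C@H](Cl)C1
F2 | step 19 | C3 trifluoromethanesulfonate of 28 | CC1(C)[C@H](OS(=O)(=O)C(F)(F)F)C[C@@H](OC(=O)O2)[C@@]1(C)[C@]21CC[C@](C)(Cl)[C@@H](Br)C1
F3 | step 13 | cyclohexenol from ring-closing metathesis of 18 (C4'=C5' alkene; C5 OBoc; C3 OTBS) | CC1(C)[C@H](O[Si](C)(C)C(C)(C)C)C[C@@H](OC(=O)OC(C)(C)C)[C@@]1(C)[C@@]1(O)CCC(C)=CC1
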